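## Retrosynthetic overview

1. Target 20 ⇐ 18: the C5 phenol is carried as a methyl ether, removed at the end by chelation to the C4 ketone, and the acid as its methyl ester.
2. The strategy rests on the C3 methyl group beside the C4 ketone in the pyranone ring (O1–C2–C3–C4–C4a–C8a). Cutting C3–C4 gives aldehyde 16, whose C4a formyl group adds across the vinyl group of the (R)-but-3-en-2-yl ether on O1 (acyl carbon to the internal carbon, hydrogen to the terminal one).
3. 16 ⇐ salicylaldehyde 14 + (S)-but-3-en-2-ol (Mitsunobu, inversion, sets C2). 14 ⇐ phenol 9 by reverse-prenyl ether/Claisen shift and ortho-formylation. With OMe on both oxygens flanking the side chain, the two free ring positions of 9 are equivalent, so no regiochemical choice arises.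
4. 9 ⇐ dihydrocoumarin 6 (methanolysis/O-methylation, debenzylation) ⇐ coumarin 5 (copper hydride asymmetric conjugate reduction, sets the benzylic centre) ⇐ Pechmann coumarin 3 from 1 and 2.
5. Ring order: benzene ring from 1; a temporary lactone ring is closed in step 1 and opened in step 5; the pyranone ring is closed last, in step 12.

Key step: step 12

Assumption: the facial sense of the copper hydride reduction (step 4) is taken from the quadrant model for β,β-disubstituted unsaturated lactones; (S)-DTBM-SEGPHOS is written, and the other ligand enantiomer would be used if the first correlation of 6 shows the opposite face is reduced.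

## Route

Step 1
Reactants: 1 phloroglucinol; 2 ethyl 3-oxooctanoate
Product: 3 5,7-dihydroxy-4-pentyl-2H-chromen-2-one
Conditions: conc. H2SO4, 0 °C to rt
Reagents that add atoms: none
Why: Pechmann condensation, in which acid-promoted transesterification and ring closure onto the strongly activated, threefold-symmetric ring of 1 should give a single coumarin.

Step 2
Reactants: 3 5,7-dihydroxy-4-pentyl-2H-chromen-2-one
Product: 4 7-(benzyloxy)-5-hydroxy-4-pentyl-2H-chromen-2-one
Conditions: BnBr (1.0 equiv), K2CO3 (1.0 equiv), acetone, rt to 50 °C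
Reagents that add atoms: benzyl bromide, BrCc1ccccc1
Why: Williamson etherification, expected at O7 because this is the less hindered and, in 5,7-dihydroxy-4-alkylcoumarins, the more readily alkylated hydroxyl, whereas 5-OH is shielded by the peri pentyl group.

Step 3
Reactants: 4 7-(benzyloxy)-5-hydroxy-4-pentyl-2H-chromen-2-one
Product: 5 7-(benzyloxy)-5-methoxy-4-pentyl-2H-chromen-2-one
Conditions: MeI, K2CO3, DMF, rt
Reagents that add atoms: iodomethane, CI
Why: Williamson methylation of the one remaining phenol, which has no competing site.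

Step 4
Reactants: 5 7-(benzyloxy)-5-methoxy-4-pentyl-2H-chromen-2-one
Product: 6 (4R)-7-(benzyloxy)-5-methoxy-4-pentyl-3,4-dihydro-2H-chromen-2-one
Conditions: Cu(OAc)2·H2O (3 mol%), (S)-DTBM-SEGPHOS (3 mol%), (EtO)2MeSiH (1.5 equiv), t-BuOH (1.1 equiv), toluene, 0 °C to rt; aq. NH4F
Reagents that add atoms: none
Why: Asymmetric conjugate reduction (1,4-hydrosilylation) by a bisphosphine-ligated copper hydride, a known reaction of 4-substituted coumarins, in which the chiral ligand directs hydride to one face of C4 and so sets the (R) benzylic centre, and t-BuOH protonates the copper enolate.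

Step 5
Reactants: 6 (4R)-7-(benzyloxy)-5-methoxy-4-pentyl-3,4-dihydro-2H-chromen-2-one
Product: 8 methyl (3R)-3-[4-(benzyloxy)-2,6-dimethoxyphenyl]octanoate, via ring-opened sodium phenolate methyl ester 7 (not isolated)
Conditions: NaOMe (1.3 equiv), MeOH, rt; then MeI (3 equiv), DMF, 40 °C
Reagents that add atoms: sodium methoxide, C[O-].[Na+]; iodomethane, CI
Why: Methanolysis of the aryl lactone (acyl substitution driven by release of the phenoxide) followed by Williamson methylation of that phenoxide before it can relactonize, with the stereocentre β to the ester and therefore not epimerizable.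

Step 6
Reactants: 8 methyl (3R)-3-[4-(benzyloxy)-2,6-dimethoxyphenyl]octanoate
Product: 9 methyl (3R)-3-(4-hydroxy-2,6-dimethoxyphenyl)octanoate
Conditions: H2 (1 atm), 10% Pd/C, EtOAc, rt
Reagents that add atoms: none
Why: Hydrogenolysis of the benzyl ether, carried out before any alkene or aldehyde is present, frees the phenol para to the side chain.

Step 7
Reactants: 10 2-methylbut-3-en-2-ol
Product: 11 tert-butyl 2-methylbut-3-en-2-yl carbonate
Conditions: n-BuLi, THF, −78 °C; Boc2O, −78 °C to rt; H2O
Reagents that add atoms: di-tert-butyl dicarbonate, CC(C)(C)OC(=O)OC(=O)OC(C)(C)C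
Why: Alkoxycarbonylation of the lithium tertiary alkoxide with Boc2O, the usual preparation of tertiary allylic carbonates.

Step 8
Reactants: 9 methyl (3R)-3-(4-hydroxy-2,6-dimethoxyphenyl)octanoate; 11 tert-butyl 2-methylbut-3-en-2-yl carbonate
Product: 12 methyl (3R)-3-{2,6-dimethoxy-4-[(2-methylbut-3-en-2-yl)oxy]phenyl}octanoate
Conditions: Pd(PPh3)4 (3 mol%), THF, 0–4 °C
Reagents that add atoms: none
Why: Tsuji–Trost decarboxylative O-allylation, in which the phenoxide attacks the more substituted terminus of the 1,1-dimethylallyl palladium cation under kinetic control at low temperature to give the tertiary (reverse-prenyl) ether.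

Step 9
Reactants: 12 methyl (3R)-3-{2,6-dimethoxy-4-[(2-methylbut-3-en-2-yl)oxy]phenyl}octanoate
Product: 13 methyl (3R)-3-[4-hydroxy-2,6-dimethoxy-3-(3-methylbut-2-en-1-yl)phenyl]octanoate
Conditions: N,N-diethylaniline, 120 °C
Reagents that add atoms: none
Why: Aromatic Claisen rearrangement of the 1,1-dimethylallyl aryl ether, a [3,3] shift that delivers a linear prenyl group to an ortho carbon; the two ortho positions are equivalent and the basic solvent suppresses chroman formation.

Step 10
Reactants: 13 methyl (3R)-3-[4-hydroxy-2,6-dimethoxy-3-(3-methylbut-2-en-1-yl)phenyl]octanoate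
Product: 14 methyl (3R)-3-[3-formyl-4-hydroxy-2,6-dimethoxy-5-(3-methylbut-2-en-1-yl)phenyl]octanoate
Conditions: MgCl2 (anhydrous), Et3N, (CH2O)n, MeCN, reflux; 1 M HCl
Reagents that add atoms: paraformaldehyde (as formaldehyde), C=O
Why: Casnati–Skattebøl magnesium-mediated ortho-formylation, in which the magnesium phenoxide directs formaldehyde to the only free ortho position and a second formaldehyde oxidizes the benzylic alkoxide, under non-acidic conditions that spare the prenyl group next to the phenol.

Step 11
Reactants: 14 methyl (3R)-3-[3-formyl-4-hydroxy-2,6-dimethoxy-5-(3-methylbut-2-en-1-yl)phenyl]octanoate; 15 (S)-but-3-en-2-ol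
Product: 16 methyl (3R)-3-[4-{[(2R)-but-3-en-2-yl]oxy}-3-formyl-2,6-dimethoxy-5-(3-methylbut-2-en-1-yl)phenyl]octanoate
Conditions: PPh3, DIAD, toluene, 0 °C to rt
Reagents that add atoms: none
Why: Mitsunobu reaction, in which the acidic salicylaldehyde-type phenol displaces the oxyphosphonium of the secondary allylic alcohol by SN2 with inversion, turning the (S) alcohol into the (R) ether carbon that becomes C2.

Step 12
Reactants: 16 methyl (3R)-3-[4-{[(2R)-but-3-en-2-yl]oxy}-3-formyl-2,6-dimethoxy-5-(3-methylbut-2-en-1-yl)phenyl]octanoate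
Product: 18 methyl (3R)-3-[(2R,3R)-5,7-dimethoxy-2,3-dimethyl-8-(3-methylbut-2-en-1-yl)-4-oxo-3,4-dihydro-2H-chromen-6-yl]octanoate, via cis-(2R,3S) C3 epimer 17 (not isolated)
Conditions: 3-mesityl-5,6,7,8-tetrahydro-4H-cyclohepta[d]thiazol-3-ium perchlorate (20 mol%), DBU (20 mol%), 1,4-dioxane, 120 °C, sealed tube
Reagents that add atoms: none
Why: The thiazolylidene adds to the formyl group and proton transfer gives the Breslow enaminol, which reacts with the tethered vinyl group in a concerted, asynchronous Conia-ene-like step: its nucleophilic carbon bonds to the internal alkene carbon (C3–C4) while the enol proton passes to the terminal carbon (the C3 methyl group), after which the adduct collapses to the C4 ketone and free carbene. The closest known reaction is the carbene-catalysed intramolecular hydroacylation of unactivated alkenes in 2-allyloxybenzaldehydes to 3-methylchroman-4-ones. The pyranone ring (O1, C2, C3, C4, C4a, C8a) closes in the 6-exo-trig mode. The new C3 centre is controlled by the C2 centre installed in step 11: any cis epimer 17 should epimerize through the enol under the basic conditions to the diequatorial trans (2R,3R) isomer. Six- over seven-membered ring formation is secured by the geometry of the intramolecular proton delivery to the terminal carbon. Chemoselectivity over aromatic Claisen rearrangement is secured because the carbons that become C4a, C8 and C6 (both ortho positions and the para position of the aryl ether) are substituted, and the prenyl alkene is out of reach of the acyl anion equivalent.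

Step 13
Reactants: 18 methyl (3R)-3-[(2R,3R)-5,7-dimethoxy-2,3-dimethyl-8-(3-methylbut-2-en-1-yl)-4-oxo-3,4-dihydro-2H-chromen-6-yl]octanoate
Product: 19 methyl (3R)-3-[(2R,3R)-5-hydroxy-7-methoxy-2,3-dimethyl-8-(3-methylbut-2-en-1-yl)-4-oxo-3,4-dihydro-2H-chromen-6-yl]octanoate
Conditions: MgI2·OEt2 (excess), THF, 60 °C; dilute aq. HCl
Reagents that add atoms: none
Why: Chelation-controlled O-demethylation, in which magnesium bridges the C4 carbonyl and the peri C5 methoxy oxygen and iodide removes that methyl group by SN2, while the C7 methoxy group has no carbonyl partner; the method is known to spare a C8 prenyl group in 5-methoxy-8-prenylchroman-4-ones.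

Step 14
Reactants: 19 methyl (3R)-3-[(2R,3R)-5-hydroxy-7-methoxy-2,3-dimethyl-8-(3-methylbut-2-en-1-yl)-4-oxo-3,4-dihydro-2H-chromen-6-yl]octanoate
Product: 20 (3R)-3-[(2R,3R)-5-hydroxy-7-methoxy-2,3-dimethyl-8-(3-methylbut-2-en-1-yl)-4-oxo-3,4-dihydro-2H-chromen-6-yl]octanoic acid
Conditions: LiOH, THF/MeOH/H2O, rt; then 1 M HCl to pH 3
Reagents that add atoms: lithium hydroxide, [Li+].[OH-]
Why: Saponification of the methyl ester (and of any lactone formed in step 13), during which the C5 phenoxide deactivates the C4 ketone toward enolization so that C3 and C2 should stay untouched, and mild acidification gives the hydroxy acid, held open by the hydrogen bond between 5-OH and the C4 carbonyl.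

## Compound list

1 | phloroglucinol | Oc1cc(O)cc(O)c1 | starting material
2 | ethyl 3-oxooctanoate | CCCCCC(=O)CC(=O)OCC | starting material
3 | 5,7-dihydroxy-4-pentyl-2H-chromen-2-one | CCCCCC1=CC(=O)Oc2cc(O)cc(O)c12 | intermediate
4 | 7-(benzyloxy)-5-hydroxy-4-pentyl-2H-chromen-2-one | CCCCCC1=CC(=O)Oc2cc(OCc3ccccc3)cc(O)c12 | intermediate
5 | 7-(benzyloxy)-5-methoxy-4-pentyl-2H-chromen-2-one | CCCCCC1=CC(=O)Oc2cc(OCc3ccccc3)cc(OC)c12 | intermediate
6 | (4R)-7-(benzyloxy)-5-methoxy-4-pentyl-3,4-dihydro-2H-chromen-2-one | CCCCC[C@@H]1CC(=O)Oc2cc(OCc3ccccc3)cc(OC)c12 | intermediate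
7 | sodium 5-(benzyloxy)-3-methoxy-2-[(3R)-1-methoxy-1-oxooctan-3-yl]phenolate | CCCCC[C@H](CC(=O)OC)c1c([O-])cc(OCc2ccccc2)cc1OC.[Na+] | intermediate
8 | methyl (3R)-3-[4-(benzyloxy)-2,6-dimethoxyphenyl]octanoate | CCCCC[C@H](CC(=O)OC)c1c(OC)cc(OCc2ccccc2)cc1OC | intermediate
9 | methyl (3R)-3-(4-hydroxy-2,6-dimethoxyphenyl)octanoate | CCCCC[C@H](CC(=O)OC)c1c(OC)cc(O)cc1OC | intermediate
10 | 2-methylbut-3-en-2-ol | CC(C)(O)C=C | starting material
11 | tert-butyl 2-methylbut-3-en-2-yl carbonate | CC(C)(C)OC(=O)OC(C)(C)C=C | intermediate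
12 | methyl (3R)-3-{2,6-dimethoxy-4-[(2-methylbut-3-en-2-yl)oxy]phenyl}octanoate | CCCCC[C@H](CC(=O)OC)c1c(OC)cc(OC(C)(C)C=C)cc1OC | intermediate
13 | methyl (3R)-3-[4-hydroxy-2,6-dimethoxy-3-(3-methylbut-2-en-1-yl)phenyl]octanoate | CCCCC[C@H](CC(=O)OC)c1c(OC)cc(O)c(CC=C(C)C)c1OC | intermediate
14 | methyl (3R)-3-[3-formyl-4-hydroxy-2,6-dimethoxy-5-(3-methylbut-2-en-1-yl)phenyl]octanoate | CCCCC[C@H](CC(=O)OC)c1c(OC)c(C=O)c(O)c(CC=C(C)C)c1OC | intermediate
15 | (S)-but-3-en-2-ol | O[C@@H](C)C=C | starting material
16 | methyl (3R)-3-[4-{[(2R)-but-3-en-2-yl]oxy}-3-formyl-2,6-dimethoxy-5-(3-methylbut-2-en-1-yl)phenyl]octanoate | CCCCC[C@H](CC(=O)OC)c1c(OC)c(C=O)c(O[C@H](C)C=C)c(CC=C(C)C)c1OC | intermediate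
17 | methyl (3R)-3-[(2R,3S)-5,7-dimethoxy-2,3-dimethyl-8-(3-methylbut-2-en-1-yl)-4-oxo-3,4-dihydro-2H-chromen-6-yl]octanoate (cis) | CCCCC[C@H](CC(=O)OC)c1c(OC)c2c(c(CC=C(C)C)c1OC)O[C@H](C)[C@H](C)C2=O | intermediate
18 | methyl (3R)-3-[(2R,3R)-5,7-dimethoxy-2,3-dimethyl-8-(3-methylbut-2-en-1-yl)-4-oxo-3,4-dihydro-2H-chromen-6-yl]octanoate (trans) | CCCCC[C@H](CC(=O)OC)c1c(OC)c2c(c(CC=C(C)C)c1OC)O[C@H](C)[C@@H](C)C2=O | intermediate
19 | methyl (3R)-3-[(2R,3R)-5-hydroxy-7-methoxy-2,3-dimethyl-8-(3-methylbut-2-en-1-yl)-4-oxo-3,4-dihydro-2H-chromen-6-yl]octanoate | CCCCC[C@H](CC(=O)OC)c1c(O)c2c(c(CC=C(C)C)c1OC)O[C@H](C)[C@@H](C)C2=O | intermediate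
20 | (3R)-3-[(2R,3R)-5-hydroxy-7-methoxy-2,3-dimethyl-8-(3-methylbut-2-en-1-yl)-4-oxo-3,4-dihydro-2H-chromen-6-yl]octanoic acid | CCCCC[C@H](CC(=O)O)c1c(O)c2c(c(CC=C(C)C)c1OC)O[C@H](C)[C@@H](C)C2=O | target

## Step count and risks

Total step count: 14. Longest linear sequence: 13 steps (steps 1–6 and 8–14; step 7 is a one-step side branch).

Steps most likely to fail:

1. Step 12 (key step). Addition of the carbene to an aldehyde flanked by two ortho oxygens may be slow. At 120 °C the base could then open the product ring reversibly by β-elimination of the phenoxide (retro-oxa-Michael), which would erode the C2 configuration, or leave C3 incompletely equilibrated. Fallback (radical closure of the same C3–C4 bond): setting out from 16, Pinnick oxidation (NaClO2, NaH2PO4, 2-methyl-2-butene, t-BuOH/H2O) would give the corresponding benzoic acid F1. PhSeSePh/PBu3 would convert this into the Se-phenyl selenoester F2. Bu3SnH and AIBN in benzene at 80 °C would then generate the aroyl radical, which adds 6-exo-trig to the vinyl group; hydrogen abstraction by the resulting primary radical gives 18 (any 17 being equilibrated with a trace of DBU at rt), where the route is rejoined.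

2. Step 4. Hydride transfer to the β-carbon may be slow, because the 5- and 7-oxygens donate into it and the peri methoxy group hinders it. That would leave time for over-reduction of the product lactone to the lactol or give insufficient facial selectivity. Fallback (racemic reduction and resolution): setting out from 5, Mg turnings in MeOH at rt would reduce the C3–C4 double bond by electron transfer, and the magnesium methoxide formed would open the lactone to the racemic hydroxy ester F3. MeI/K2CO3 in DMF would give racemic methyl 3-[4-(benzyloxy)-2,6-dimethoxyphenyl]octanoate F4. Preparative chromatography on a chiral stationary phase would then deliver the R enantiomer, which is 8.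

3. Step 11. SN2 displacement at a phenol flanked by formyl and prenyl groups may be sluggish, and ionization of the allylic oxyphosphonium could lead to partial racemization or to SN2′ attack giving the linear crotyl ether. Fallback (catalyst-controlled allylic etherification instead of SN2 inversion): setting out from 14, (E)-but-2-en-1-yl methyl carbonate with Pd2(dba)3·CHCl3 and the DACH-phenyl Trost bisphosphine ligand, in the enantiomer that gives the R ether, would form the branched aryl but-3-en-2-yl ether by phenoxide attack on the π-crotyl palladium complex. This gives 16 directly without new intermediates.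

## Further compounds

F1 | step 12 | 2-{[(2R)-but-3-en-2-yl]oxy}-4,6-dimethoxy-5-[(3R)-1-methoxy-1-oxooctan-3-yl]-3-(3-methylbut-2-en-1-yl)benzoic acid | CCCCC[C@H](CC(=O)OC)c1c(OC)c(C(=O)O)c(O[C@H](C)C=C)c(CC=C(C)C)c1OC
F2 | step 12 | Se-phenyl 2-{[(2R)-but-3-en-2-yl]oxy}-4,6-dimethoxy-5-[(3R)-1-methoxy-1-oxooctan-3-yl]-3-(3-methylbut-2-en-1-yl)benzenecarboselenoate | CCCCC[C@H](CC(=O)OC)c1c(OC)c(C(=O)[Se]c2ccccc2)c(O[C@H](C)C=C)c(CC=C(C)C)c1OC
F3 | step 4 | racemic methyl 3-[4-(benzyloxy)-2-hydroxy-6-methoxyphenyl]octanoate | CCCCCC(CC(=O)OC)c1c(O)cc(OCc2ccccc2)cc1OC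
F4 | step 4 | racemic methyl 3-[4-(benzyloxy)-2,6-dimethoxyphenyl]octanoate | CCCCCC(CC(=O)OC)c1c(OC)cc(OCc2ccccc2)cc1OC
F0 | step 11 | none | none
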